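**Retrosynthetic overview**
- The target is a biflavone. Unit 1 (5,4'-dihydroxy-7-methoxyflavone) is bonded through C3' of its ring B to C3 of unit 2 (5,7,4'-trihydroxyflavone).
- The plan rests on ring A of unit 2 (C4a, C5, C6, C7, C8, C8a, with oxygens on C5, C7 and C8a). This ring is the 1,3,5-trioxygenated benzene of free phloroglucinol, whose three C–H and three OH sites are interchangeable, so it enters unprotected and raises no regiochemical question.
- After removal of three isopropyl ethers, the last disconnection cuts C4–C4a and O1–C2 of ring C of unit 2. This gives phloroglucinol and a methyl α-aryl-β-aryl-β-ketoester in which the crowded C3–C3' bond already exists as an sp3 carbon–aryl bond.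
- The ketoester comes from C-aroylation of a flavonyl-substituted arylacetate (C2–C3 of unit 2). The flavone of unit 1 comes from a chalcone (Claisen–Schmidt, then I2/DMSO) built from a mono-isopropylated acetophenone and a formylated 2-hydroxyphenylacetic acid derivative.
- Ring order: all four benzene rings are bought, ring C of unit 1 closes in step 6 and ring C of unit 2 closes in step 9.

Key step: step 9

Assumption: the SMILES carries no axial descriptor for the C3'–C3 biaryl bond, so the target is treated as achiral. The α-carbon of the ketoester is racemic and enolisable and is lost as a stereocentre in the key step.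

**Step 1**
Reactants: 1 2-hydroxyphenylacetic acid
Product: 2 isopropyl 2-(2-isopropoxyphenyl)acetate
Conditions: 2-bromopropane (3 equiv), K2CO3 (3 equiv), DMF, 65 °C
Reagents that add atoms: 2-bromopropane CC(C)Br
Why: Williamson etherification of the phenoxide and SN2 esterification of the carboxylate occur in one operation under basic conditions that prevent lactonisation, and the ester is needed because the formylating agent of step 2 would turn a free acid into its chloride.

**Step 2**
Reactants: 2 isopropyl 2-(2-isopropoxyphenyl)acetate
Product: 3 isopropyl 2-(5-formyl-2-isopropoxyphenyl)acetate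
Conditions: Cl2CHOMe (1.3 equiv), TiCl4 (2.2 equiv), CH2Cl2, –10 to 0 °C; then ice, 1 M HCl
Reagents that add atoms: dichloromethyl methyl ether COC(Cl)Cl; water O
Why: In this Rieche formylation the isopropoxy group, the strongest donor, directs the electrophile to its para position C5 because its free ortho position is shielded by the branched ether, and a short time at or below 0 °C should spare the non-chelated isopropyl ether and the ester.

**Step 3**
Reactants: 4 2',6'-dihydroxy-4'-methoxyacetophenone
Product: 5 2'-hydroxy-6'-isopropoxy-4'-methoxyacetophenone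
Conditions: 2-bromopropane (1.1 equiv), K2CO3 (1.2 equiv), DMF, 50 °C
Reagents that add atoms: 2-bromopropane CC(C)Br
Why: In this Williamson monoalkylation the two hydroxyls are equivalent, and once one is etherified the other is locked in a strong hydrogen bond to the acetyl oxygen and reacts much more slowly, so one equivalent of halide should stop at the monoether.

**Step 4**
Reactants: 3 isopropyl 2-(5-formyl-2-isopropoxyphenyl)acetate; 5 2'-hydroxy-6'-isopropoxy-4'-methoxyacetophenone
Product: 7 (E)-2-{5-[3-(2-hydroxy-6-isopropoxy-4-methoxyphenyl)-3-oxoprop-1-en-1-yl]-2-isopropoxyphenyl}acetic acid (chalcone acid), via potassium formylarylacetate 6 (not isolated)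
Conditions: KOH (10 equiv), EtOH–H2O, 0 °C to rt, 1 h; then 5, rt, 48 h; then cold 2 M HCl to pH 2
Reagents that add atoms: potassium hydroxide [K+].[OH-]
Why: This Claisen–Schmidt condensation is run on the carboxylate because the ArCH2CO2R methylene of the ester is more acidic than the acetyl CH3 and would compete for the aldehyde, so hydroxide first saponifies the ester, after which only the methyl ketone can enolise and E1cB loss of water gives the conjugated E-enone under thermodynamic control.

**Step 5**
Reactants: 7 chalcone acid
Product: 8 methyl (E)-2-{5-[3-(2-hydroxy-6-isopropoxy-4-methoxyphenyl)-3-oxoprop-1-en-1-yl]-2-isopropoxyphenyl}acetate (chalcone ester)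
Conditions: MeI (1.2 equiv), KHCO3 (1.5 equiv), DMF, rt
Reagents that add atoms: methyl iodide CI
Why: This is an SN2 esterification of the carboxylate in which hydrogencarbonate deprotonates only the carboxylic acid and leaves untouched the chelated 2'-hydroxyl that the next step needs.

**Step 6**
Reactants: 8 chalcone ester
Product: 10 methyl 2-[2-isopropoxy-5-(5-isopropoxy-7-methoxy-4-oxo-4H-chromen-2-yl)phenyl]acetate (flavone ester), via racemic flavanone 9 (not isolated)
Conditions: I2 (10 mol %), DMSO, 130 °C, 2 h
Reagents that add atoms: none
Why: In this iodine/DMSO oxidative cyclisation of a 2'-hydroxychalcone a 6-endo-trig oxa-Michael closure forms ring C of unit 1 as the flavanone, α-iodination and loss of HI follow, and DMSO reoxidises HI so that iodine stays catalytic and the poorly enolisable ester CH2 is left alone.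

**Step 7**
Reactants: 11 4-isopropoxybenzoic acid
Product: 12 4-isopropoxybenzoyl chloride
Conditions: (COCl)2 (1.5 equiv), DMF (cat.), CH2Cl2, 0 °C to rt; concentrated and used crude
Reagents that add atoms: oxalyl chloride O=C(Cl)C(=O)Cl
Why: This is a standard acid chloride formation through the chloroiminium species from DMF, and it gives only gaseous by-products, so the crude chloride can be used directly.

**Step 8**
Reactants: 10 flavone ester; 12 4-isopropoxybenzoyl chloride
Product: 14 methyl 2-[2-isopropoxy-5-(5-isopropoxy-7-methoxy-4-oxo-4H-chromen-2-yl)phenyl]-3-(4-isopropoxyphenyl)-3-oxopropanoate (racemic β-ketoester), via lithium ester enolate 13 (not isolated)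
Conditions: LiHMDS (2.2 equiv), THF, –78 °C, 30 min; then 12 (1.1 equiv), –78 to –40 °C; AcOH quench at –78 °C
Reagents that add atoms: none
Why: In this crossed Claisen-type C-acylation of a lithium ester enolate with an aroyl chloride, LiHMDS removes the benzylic ester proton (pKa about 23) but is too weak for the chromone C3–H and too bulky to add at C2, and the second equivalent converts the more acidic β-ketoester into its enolate as it forms, which prevents proton exchange with unreacted 13.

**Step 9**
Reactants: 14 racemic β-ketoester; 15 phloroglucinol (anhydrous)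
Product: 18 5,7-dihydroxy-2-(4-isopropoxyphenyl)-3-[2-isopropoxy-5-(5-isopropoxy-7-methoxy-4-oxo-4H-chromen-2-yl)phenyl]-4H-chromen-4-one (tri-O-isopropyl biflavone), via aroyl(aryl)ketene 16 (not isolated), via acylphloroglucinol diketone 17 (not isolated)
Conditions: 15 (3 equiv, dried at 110 °C in vacuo), Ph2O, 245 °C, Ar sweep with distillative removal of MeOH and H2O, 1–2 h
Reagents that add atoms: none
Why: Heated well beyond 200 °C, 14 loses methanol from its hydrogen-bonded enol through a six-membered transition state and becomes ketene 16; addition of a phenolic oxygen to 16 can revert at this temperature, whereas attack by a ring carbon of 15 followed by rearomatisation gives the chelated aryl ketone 17 and so sets C4–C4a. One of the two equivalent ortho hydroxyls of 17 then adds to the 4-isopropoxyphenyl ketone in a 6-exo-trig closure, and loss of water from the hemiketal gives the aromatic pyranone (O1–C2, ring C of unit 2), the irreversible end point that drains all equilibria. The closest known reaction type is the Mentzer thermal chromone synthesis from phenols and β-ketoesters, which has been run with phloroglucinol and with α-substituted, including α-aryl, ketoesters. No stereocentre arises, since the racemic α-carbon of 14 ends as the sp2 carbon C3. The selectivity needed is chromone over coumarin, which should follow from the acid-free medium, in which the ester carbon reaches the ring first as the ketene, and from the α-aryl group, which blocks Pechmann-type attack of the ring on the ketone; site selectivity is not needed because all C–H and OH positions of 15 are equivalent. Excess dry 15 and continuous removal of methanol and water should hold back a second annulation and the hydration and decarboxylation of 16, and the isopropyl ether on C4' of unit 1 stops that oxygen from condensing with the same ketone to a benzofuran.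

**Step 10**
Reactants: 18 tri-O-isopropyl biflavone
Product: 19 5,7-dihydroxy-3-[2-hydroxy-5-(5-hydroxy-7-methoxy-4-oxo-4H-chromen-2-yl)phenyl]-2-(4-hydroxyphenyl)-4H-chromen-4-one (target)
Conditions: BCl3 (1 M in CH2Cl2, 10 equiv), CH2Cl2, –78 °C to rt; then ice, 1 M HCl
Reagents that add atoms: none
Why: In this Lewis-acid dealkylation BCl3 binds the ether oxygens and the secondary isopropyl groups leave as 2-chloropropane by a cation-like path closed to a methyl group, and the C7 methoxy, which has no neighbouring carbonyl to chelate boron, should remain.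

**Compound list**
1 | 2-hydroxyphenylacetic acid | OC(=O)Cc1ccccc1O | starting material
2 | isopropyl 2-(2-isopropoxyphenyl)acetate | CC(C)OC(=O)Cc1ccccc1OC(C)C | intermediate
3 | isopropyl 2-(5-formyl-2-isopropoxyphenyl)acetate | CC(C)OC(=O)Cc1cc(C=O)ccc1OC(C)C | intermediate
4 | 2',6'-dihydroxy-4'-methoxyacetophenone | COc1cc(O)c(C(C)=O)c(O)c1 | starting material
5 | 2'-hydroxy-6'-isopropoxy-4'-methoxyacetophenone | COc1cc(O)c(C(C)=O)c(OC(C)C)c1 | intermediate
6 | potassium 2-(5-formyl-2-isopropoxyphenyl)acetate | [K+].[O-]C(=O)Cc1cc(C=O)ccc1OC(C)C | intermediate (not isolated)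
7 | (E)-chalcone acid | COc1cc(O)c(C(=O)/C=C/c2ccc(OC(C)C)c(CC(=O)O)c2)c(OC(C)C)c1 | intermediate
8 | (E)-chalcone methyl ester | COc1cc(O)c(C(=O)/C=C/c2ccc(OC(C)C)c(CC(=O)OC)c2)c(OC(C)C)c1 | intermediate
9 | methyl 2-[2-isopropoxy-5-(5-isopropoxy-7-methoxy-4-oxochroman-2-yl)phenyl]acetate (racemic flavanone) | COC(=O)Cc1cc(C2CC(=O)c3c(OC(C)C)cc(OC)cc3O2)ccc1OC(C)C | intermediate (not isolated)
10 | methyl 2-[2-isopropoxy-5-(5-isopropoxy-7-methoxy-4-oxo-4H-chromen-2-yl)phenyl]acetate | COC(=O)Cc1cc(-c2cc(=O)c3c(OC(C)C)cc(OC)cc3o2)ccc1OC(C)C | intermediate
11 | 4-isopropoxybenzoic acid | CC(C)Oc1ccc(C(=O)O)cc1 | starting material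
12 | 4-isopropoxybenzoyl chloride | CC(C)Oc1ccc(C(=O)Cl)cc1 | intermediate
13 | lithium enolate of 10 | [Li+].[O-]C(OC)=Cc1cc(-c2cc(=O)c3c(OC(C)C)cc(OC)cc3o2)ccc1OC(C)C | intermediate (not isolated)
14 | methyl 2-aryl-3-(4-isopropoxyphenyl)-3-oxopropanoate carrying protected unit 1 (racemic) | COC(=O)C(C(=O)c1ccc(OC(C)C)cc1)c1cc(-c2cc(=O)c3c(OC(C)C)cc(OC)cc3o2)ccc1OC(C)C | intermediate
15 | phloroglucinol | Oc1cc(O)cc(O)c1 | starting material
16 | (4-isopropoxybenzoyl)(aryl)ketene carrying protected unit 1 | O=C=C(C(=O)c1ccc(OC(C)C)cc1)c1cc(-c2cc(=O)c3c(OC(C)C)cc(OC)cc3o2)ccc1OC(C)C | intermediate (not isolated)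
17 | 2-aryl-1-(4-isopropoxyphenyl)-3-(2,4,6-trihydroxyphenyl)propane-1,3-dione | O=C(c1c(O)cc(O)cc1O)C(C(=O)c1ccc(OC(C)C)cc1)c1cc(-c2cc(=O)c3c(OC(C)C)cc(OC)cc3o2)ccc1OC(C)C | intermediate (not isolated)
18 | tri-O-isopropyl biflavone (isopropyl on C5–O and C4'–O of unit 1 and C4'–O of unit 2) | COc1cc(OC(C)C)c2c(=O)cc(-c3ccc(OC(C)C)c(-c4c(-c5ccc(OC(C)C)cc5)oc5cc(O)cc(O)c5c4=O)c3)oc2c1 | intermediate
19 | target biflavone | COc1cc(O)c2c(=O)cc(-c3ccc(O)c(-c4c(-c5ccc(O)cc5)oc5cc(O)cc(O)c5c4=O)c3)oc2c1 | target

**Step count**
- Total steps: 10.
- Longest linear sequence: 8 (steps 1, 2, 4, 5, 6, 8, 9, 10).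

**Steps most likely to fail**

1. **Step 9.**
   - Risks: hydration of the ketene by the water of cyclodehydration, followed by decarboxylation. Thermal loss of the isopropyl group next to the ketene carbon, followed by furan closure. Competing closure in the coumarin sense. General decomposition at the temperature required.
   - Fallback: this sets out from 10 and forms the same ring in stages by deoxybenzoin chemistry.
     - Saponification of 10 (LiOH, THF–H2O, rt) should give the arylacetic acid F1.
     - Friedel–Crafts acylation of 15 with F1 in BF3·OEt2 at 80 °C is the usual entry to isoflavone precursors, and BF3 is a far weaker dealkylating agent than BCl3. It should give the 2,4,6-trihydroxyphenyl benzyl ketone F2.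
     - Heating F2 with 12 (3.5 equiv) and K2CO3 in acetone should bring about O-aroylation, Baker–Venkataraman transfer of an ortho aroyl group to the benzylic carbon and ring closure. The product is the 5,7-bis(4-isopropoxybenzoate) F3.
     - K2CO3 in MeOH at rt removes both esters and brings the route back at 18.

2. **Step 8.**
   - Risks: O-acylation of the hindered enolate, further acylation of the product enolate, or retro-Claisen cleavage during quench and work-up.
   - Fallback: this sets out from 10 and replaces acylation by aldol addition and oxidation.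
     - Enolate 13 (LiHMDS, 1.1 equiv, THF, –78 °C) is treated with commercial 4-isopropoxybenzaldehyde and quenched cold. This should give the β-hydroxy ester F4 as a diastereomer mixture of no consequence.
     - Dess–Martin periodinane in CH2Cl2 oxidises the carbinol and brings the route back at 14.

3. **Step 2.**
   - Risks: Lewis-acid-induced loss of the isopropyl ether, or incomplete para selectivity of the electrophilic substitution.
   - Fallback: this sets out from 2 and separates site selection from carbon introduction.
     - Para-selective bromination with NBS in MeCN at rt should give the aryl bromide F5.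
     - Reductive carbonylation then converts C–Br into C–CHO and brings the route back at 3. Conditions: Pd(OAc)2, di(1-adamantyl)-n-butylphosphine, TMEDA, CO/H2 at 5 bar, toluene, 100 °C.

**Further compounds**
F1 | step 9 | 2-[2-isopropoxy-5-(5-isopropoxy-7-methoxy-4-oxo-4H-chromen-2-yl)phenyl]acetic acid | OC(=O)Cc1cc(-c2cc(=O)c3c(OC(C)C)cc(OC)cc3o2)ccc1OC(C)C
F2 | step 9 | 2-[2-isopropoxy-5-(5-isopropoxy-7-methoxy-4-oxo-4H-chromen-2-yl)phenyl]-1-(2,4,6-trihydroxyphenyl)ethanone | O=C(Cc1cc(-c2cc(=O)c3c(OC(C)C)cc(OC)cc3o2)ccc1OC(C)C)c1c(O)cc(O)cc1O
F3 | step 9 | 5,7-bis(4-isopropoxybenzoate) of 18 | COc1cc(OC(C)C)c2c(=O)cc(-c3ccc(OC(C)C)c(-c4c(-c5ccc(OC(C)C)cc5)oc5cc(OC(=O)c6ccc(OC(C)C)cc6)cc(OC(=O)c6ccc(OC(C)C)cc6)c5c4=O)c3)oc2c1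
F4 | step 8 | methyl 3-hydroxy-2-[2-isopropoxy-5-(5-isopropoxy-7-methoxy-4-oxo-4H-chromen-2-yl)phenyl]-3-(4-isopropoxyphenyl)propanoate (racemic diastereomer mixture) | COC(=O)C(C(O)c1ccc(OC(C)C)cc1)c1cc(-c2cc(=O)c3c(OC(C)C)cc(OC)cc3o2)ccc1OC(C)C
F5 | step 2 | isopropyl 2-(5-bromo-2-isopropoxyphenyl)acetate | CC(C)OC(=O)Cc1cc(Br)ccc1OC(C)C
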